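At early times the loss of Q, which takes up J stepwise to G, E, X and D in a closed isothermal flask, looks like a pseudo-first-order decay at a rate k·J, with k a rate constant, since −ln(Q/Q₀) divided by J₀t, with Q₀ and J₀ the charges, reads 0.00135 L mol⁻¹ min⁻¹ in larch at 0.833 d and 0.00130 L mol⁻¹ min⁻¹ in birch at 0.417 d. By 5.00 d you read 6.51 × 10⁻⁴ L mol⁻¹ min⁻¹ in larch and 4.30 × 10⁻⁴ L mol⁻¹ min⁻¹ in birch.

the same everywhere: Q 0.093 M
- larch: J 0.11 M; run made earlier
- birch: J 0.30 M; run made earlier
- south-east: J 0.0930 M; time 5.0 d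
- south: J 0.190 M; time 5.0 d

| run | time / d | E / % | X / % | D / % | G / % | Q / % |
|---|---|---|---|---|---|---|
| larch | 0.250 | 0 | 0.7 | 0 | 7.0 | 94.5 |
| larch | 0.833 | 0.1 | 0 | 0 | 14.3 | 83.7 |
| larch | 1.25 | 3.3 | 0.5 | 0 | 19.9 | 78.9 |
| larch | 2.00 | 3.8 | 0 | 0 | 24.2 | 72.1 |
| larch | 3.00 | 5.5 | 0 | 2.0 | 29.0 | 67.4 |
| larch | 4.00 | 6.6 | 0 | 0 | 30.5 | 61.4 |
| larch | 5.00 | 8.3 | 1.1 | 0 | 33.2 | 59.7 |
| birch | 0.417 | 2.5 | 0 | 0 | 20.2 | 79.1 |
| birch | 0.625 | 3.9 | 0.7 | 0 | 24.2 | 72.4 |
| birch | 0.833 | 4.9 | 0 | 1.9 | 26.3 | 67.3 |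
| birch | 1.25 | 7.8 | 0.5 | 0.7 | 29.9 | 61.3 |
| birch | 2.00 | 10.7 | 0.4 | 0 | 34.8 | 52.6 |
| birch | 3.00 | 12.2 | 0.6 | 0 | 40.0 | 46.3 |
| birch | 5.00 | 18.4 | 1.0 | 1.4 | 41.2 | 39.5 |

(scatter of a reading: 1 percentage point)

* which of these there is most of at the end, counted by the Q in it, south-east (X / G / E / Q)
* which of these there is most of at the end, counted by the Q in it, south (X / G / E / Q)
* the largest of these amounts at the end, in percent of the Q charged, south-east
* the largest of these amounts at the end, in percent of the Q charged, south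



My own reckoning supposes that J destroys itself in pairs, so that J falls as J₀/(1 + u), where u = bJ₀t, with b the rate constant of that loss, is the time measured in first half-lives of J. Integrating k·J then gives Q/Q₀ = (1 + u)^−a, where a = k/b. I try the round value u = 4 for birch at its last reading, which gives a = 0.577, the rate constant of the loss of Q over that of the loss of J. Larch then has u = 1.47 and comes out at 59.3 % against the 59.7 % read.

But one number isn't enough across times: birch at 2.00 d, with u = 1.60, should hold 57.6 % and reads 52.6 %, with a scatter of 1 percentage point. So you should use the rule at 5.0 d, the time of the readings it was tried on, where u = 1.24 in south-east gives 62.8 % and u = 2.53 in south gives 48.3 %. Both exceed the 41.2 % of G read in birch at that time, and birch was charged with more J than south, so I expect Q to lead.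

The forecast, slightly apart from my figures, names Q for south-east at 62.5 % and Q for south at 49 %, on its reading of the slowing as “loss of activity tied to J exposure”, or inhibition or reversal.

The largest amount is Q in south-east at 63.5 % and Q in south at 48.7 %.

    Q + J → G (k = 0.00169 L mol⁻¹ min⁻¹)
    J + G → E (k = 0.00141 L mol⁻¹ min⁻¹)
    J + E → X (k = 7.20 × 10⁻⁴ L mol⁻¹ min⁻¹)
    J + X → D (k = 0.00309 L mol⁻¹ min⁻¹)
    2 J → Z (k = 0.00146 L mol⁻¹ min⁻¹)
    D → L (k = 3.99 × 10⁻⁷ min⁻¹)

At the start of south, the loss of two J to Z used J 3.5 times as fast as the making of G. Charged with 0.76 M of J instead, the same flask has u = 10.1 at 5.00 d, so a gives 24.9 % for Q, and that flask holds 24.7 %.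

The runs stem from a simulated flask from invented constants; scatter was added.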